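**Plan**

- Retrosynthesis: first cut the bond from C3 of the dihydropyranone to the side-chain CH2 (Negishi sp2–sp3 coupling). Then cut the ring O–CH2 bond of the oxolanone (Baeyer–Villiger oxygen insertion). Then cut both ring C–C bonds of the resulting cyclobutanone ([2+2] of a ketene with a vinyl group). Last, cut the enoate C=C (ring-closing metathesis), the ester C–O bond and the allyl–carbinol bond.
- Enabling feature: the oxolan-2-one is substituted only at C4, so its C5–C4–C3–C2 carbons are the four carbons of a 3-substituted cyclobutanone with two identical CH2 arms. That ring is the C6 vinyl group of a 6-vinyl-5,6-dihydropyran-2-one plus a two-carbon ketene. At that stage the only other π bond is the ring enoate, which an electrophilic ketene does not attack.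
- Forward order: acrolein → dienol → acrylate → dihydropyranone ring (metathesis) → cyclobutanone on the vinyl group → oxolanone ring (oxygen insertion) → bromination at C3 → union with the side chain, which is made in three steps from dihydro-β-ionone.
- Stereochemistry: C6 (R) comes from reagent-controlled allylboration of acrolein. The oxolanone centre (R) comes from a catalyst-controlled, group-selective Baeyer–Villiger migration, after dechlorination has merged both cycloadduct epimers into one ketone. The E alkene comes from syn-carboalumination of a terminal alkyne.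

Key step: step 4

Assumption: the sense of induction of the chiral scandium catalyst of step 6 on this substrate is not known beforehand; the route is written for the ligand antipode that makes the pro-R methylene arm of the cyclobutanone migrate.

**Route**

Step 1
Reactants: 1 acrolein
Product: 3 (3R)-hexa-1,5-dien-3-ol, via diisopinocampheylborinate ester 2 (not isolated)
Conditions: (+)-Ipc2B(allyl) (1 M in pentane), Et2O, −78 °C; then 3 M NaOH, 30% H2O2, 0 °C → rt
Reagents that add atoms: (+)-B-allyldiisopinocampheylborane (antipode derived from (−)-α-pinene), C=CCB([C@H]1C[C@H]2C[C@@H]([C@@H]1C)C2(C)C)[C@H]1C[C@H]2C[C@@H]([C@@H]1C)C2(C)C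
Why: Brown allylboration, in which the chair six-membered transition state of this reagent antipode should deliver the allyl group to the Re face of the aldehyde by reagent control and so set the (R) carbinol centre, with 1,2-addition only.

Step 2
Reactants: 3 (3R)-hexa-1,5-dien-3-ol
Product: 4 (3R)-hexa-1,5-dien-3-yl prop-2-enoate
Conditions: acryloyl chloride, Et3N, DMAP (cat.), CH2Cl2, 0 °C
Reagents that add atoms: acryloyl chloride, C=CC(=O)Cl
Why: DMAP-catalysed O-acylation of a secondary alcohol, which does not touch the stereocentre.

Step 3
Reactants: 4 (3R)-hexa-1,5-dien-3-yl prop-2-enoate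
Product: 5 (6R)-6-ethenyl-5,6-dihydro-2H-pyran-2-one
Conditions: second-generation Grubbs catalyst RuCl2(=CHPh)(H2IMes)(PCy3) (2 mol%), CH2Cl2 (0.01 M), 40 °C
Reagents that add atoms: none
Why: Ring-closing metathesis, in which the ruthenium carbene should load on the unhindered homoallylic alkene and close on the acrylate to the six-membered enoate, whereas closure through the vinyl group would need the slower allyl acrylate route to a butenolide, so the vinyl group should be kept.

Step 4
Reactants: 5 (6R)-6-ethenyl-5,6-dihydro-2H-pyran-2-one
Product: 6 (6R)-6-(2,2-dichloro-3-oxocyclobutyl)-5,6-dihydro-2H-pyran-2-one (both epimers at the cyclobutane carbon bound to C6)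
Conditions: Cl3CCOCl (slow addition), zinc–copper couple (Zn–Cu), POCl3, Et2O, reflux
Reagents that add atoms: trichloroacetyl chloride, ClC(Cl)(Cl)C(Cl)=O, which gives dichloroketene, ClC(Cl)=C=O, in the flask
Why: Zinc reduces trichloroacetyl chloride to dichloroketene, which should add to the vinyl group in a concerted but asynchronous ketene–alkene [2+2] cycloaddition, the electrophilic ketene carbonyl carbon bonding to the terminal CH2 and the CCl2 carbon to the internal carbon, so that both ring C–C bonds of the later lactone form at once. The closest known reaction type is the dichloroketene cycloaddition to monosubstituted alkenes such as allyl ethers and allyl esters under zinc–copper/POCl3 activation. The four-membered ring is closed by cycloaddition of two separate π components (no exo or endo ring closure is involved), and the polarity of the ketene fixes the regiochemistry (C=O carbon to the less substituted alkene carbon). The only new stereocentre, the cyclobutane carbon bound to C6, is not controlled and need not be, because removal of the chlorines in step 5 makes this carbon non-stereogenic and funnels both epimers into one ketone. The step needs chemoselectivity for the vinyl group; this is secured because the ring C3=C4 bond is an electron-poor enoate that an electrophilic ketene does not attack, and because the allylic oxygen is acylated and thus too weakly nucleophilic to divert the ketene into an O-acylation and [3,3] shift (ketene-Claisen) pathway. The C6 centre is remote from all bond changes and should be kept.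

Step 5
Reactants: 6 (6R)-6-(2,2-dichloro-3-oxocyclobutyl)-5,6-dihydro-2H-pyran-2-one
Product: 7 (6R)-6-(3-oxocyclobutyl)-5,6-dihydro-2H-pyran-2-one
Conditions: Zn dust, AcOH, rt → 50 °C
Reagents that add atoms: none
Why: Reductive dechlorination of an α,α-dichloroketone by zinc in acetic acid through zinc enolates, which leaves the enoate and the lactone alone and turns the ring carbon bound to C6 into a prostereogenic centre with two identical CH2 arms.

Step 6
Reactants: 7 (6R)-6-(3-oxocyclobutyl)-5,6-dihydro-2H-pyran-2-one
Product: 8 (6R)-6-[(3R)-5-oxooxolan-3-yl]-5,6-dihydro-2H-pyran-2-one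
Conditions: Sc(OTf)3 (5 mol%), chiral C2-symmetric N,N'-dioxide ligand (pipecolic acid-derived bis-anilide, 6 mol%), m-CPBA, EtOAc, −20 °C
Reagents that add atoms: m-CPBA, OOC(=O)c1cccc(Cl)c1
Why: Catalytic asymmetric Baeyer–Villiger oxidation of a 3-substituted cyclobutanone, in which the pro-R methylene arm of the Criegee adduct bound to the chiral scandium complex should migrate and set the (3R) centre of the oxolanone by catalyst control; because C6 is already fixed the other outcome is a diastereomer that can be removed, and the enoate is inert to the peracid.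

Step 7
Reactants: 8 (6R)-6-[(3R)-5-oxooxolan-3-yl]-5,6-dihydro-2H-pyran-2-one
Product: 10 (6R)-3-bromo-6-[(3R)-5-oxooxolan-3-yl]-5,6-dihydro-2H-pyran-2-one, via trans-3,4-dibromo lactone 9 (not isolated)
Conditions: Br2, CH2Cl2, 0 °C → rt; then Et3N, 0 °C → rt
Reagents that add atoms: bromine, BrBr
Why: Anti addition of bromine to the enoate followed by triethylamine-induced loss of HBr (removal of the acidic H at C3, E1cB type) is the established route to 3-bromo-5,6-dihydro-2H-pyran-2-ones, no other alkene is present at this stage, and both stereocentres are untouched.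

Step 8
Reactants: 11 dihydro-β-ionone
Product: 13 2-(but-3-yn-1-yl)-1,3,3-trimethylcyclohex-1-ene, via enol phosphate 12 (not isolated)
Conditions: LiN(iPr)2, THF, −78 °C; ClP(O)(OEt)2, −78 °C → rt; then LiN(iPr)2 (2.3 equiv), −78 °C → rt
Reagents that add atoms: none
Why: Kinetic deprotonation at the methyl group gives the terminal enol phosphate, and base-induced elimination of diethyl phosphate should then give the terminal alkyne (Negishi conversion of a methyl ketone into a 1-alkyne).

Step 9
Reactants: 13 2-(but-3-yn-1-yl)-1,3,3-trimethylcyclohex-1-ene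
Product: 16 (3E)-4-methyl-6-(2,6,6-trimethylcyclohex-1-en-1-yl)hex-3-en-1-ol, via alkenylalane 14 (not isolated), via lithium alkenylaluminate 15 (not isolated)
Conditions: Me3Al, Cp2ZrCl2 (0.25 equiv), CH2Cl2, rt; evaporate; n-BuLi, THF/hexane, −30 °C; ethylene oxide, 0 °C → rt; aq. HCl
Reagents that add atoms: trimethylaluminium, C[Al](C)C; ethylene oxide, C1CO1
Why: Zirconium-catalysed syn-carboalumination (Negishi) places methyl on the internal and aluminium on the terminal alkyne carbon and thereby fixes the E trisubstituted alkene, and the derived aluminate should open ethylene oxide with retention of the alkene geometry.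

Step 10
Reactants: 16 (3E)-4-methyl-6-(2,6,6-trimethylcyclohex-1-en-1-yl)hex-3-en-1-ol
Product: 17 (3E)-1-iodo-4-methyl-6-(2,6,6-trimethylcyclohex-1-en-1-yl)hex-3-ene
Conditions: I2, PPh3, imidazole, CH2Cl2, 0 °C → rt
Reagents that add atoms: iodine, II
Why: Appel-type iodination of a primary alcohol (SN2 displacement on the alkoxyphosphonium salt), which does not affect the two alkenes.

Step 11
Reactants: 17 (3E)-1-iodo-4-methyl-6-(2,6,6-trimethylcyclohex-1-en-1-yl)hex-3-ene; 10 (6R)-3-bromo-6-[(3R)-5-oxooxolan-3-yl]-5,6-dihydro-2H-pyran-2-one
Product: 19 (6R)-3-[(3E)-4-methyl-6-(2,6,6-trimethylcyclohex-1-en-1-yl)hex-3-en-1-yl]-6-[(3R)-5-oxooxolan-3-yl]-5,6-dihydro-2H-pyran-2-one, via alkylzinc iodide 18 (not isolated)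
Conditions: 17, Zn dust, LiCl, THF, 40 °C; decant from excess zinc; then 10, PdCl2(dppf) (5 mol%), THF/NMP, 40 °C
Reagents that add atoms: none
Why: Negishi sp3–sp2 cross-coupling, in which zinc inserts into the primary C–I bond and the alkylzinc iodide transmetalates to the alkenylpalladium bromide formed by oxidative addition of zerovalent palladium into the activated C3–Br bond, the wide bite angle of dppf favouring reductive elimination over β-hydride elimination; the organozinc should not attack either lactone, and no stereocentre or alkene geometry is touched.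

**Compound list**

1 | acrolein (prop-2-enal) | C=CC=O | starting material
2 | (3R)-hexa-1,5-dien-3-yl bis[(+)-isopinocampheyl]borinate | C=CC[C@H](C=C)OB([C@H]1C[C@H]2C[C@@H]([C@@H]1C)C2(C)C)[C@H]1C[C@H]2C[C@@H]([C@@H]1C)C2(C)C | intermediate
3 | (3R)-hexa-1,5-dien-3-ol | C=CC[C@H](C=C)O | intermediate
4 | (3R)-hexa-1,5-dien-3-yl prop-2-enoate | C=CC[C@H](C=C)OC(=O)C=C | intermediate
5 | (6R)-6-ethenyl-5,6-dihydro-2H-pyran-2-one | O=C1C=CC[C@H](C=C)O1 | intermediate
6 | (6R)-6-(2,2-dichloro-3-oxocyclobutyl)-5,6-dihydro-2H-pyran-2-one, both epimers at the cyclobutane carbon bound to C6 | O=C1C=CC[C@H](C2CC(=O)C2(Cl)Cl)O1 | intermediate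
7 | (6R)-6-(3-oxocyclobutyl)-5,6-dihydro-2H-pyran-2-one | O=C1C=CC[C@H](C2CC(=O)C2)O1 | intermediate
8 | (6R)-6-[(3R)-5-oxooxolan-3-yl]-5,6-dihydro-2H-pyran-2-one | O=C1C=CC[C@H]([C@H]2COC(=O)C2)O1 | intermediate
9 | (6R)-3,4-dibromo-6-[(3R)-5-oxooxolan-3-yl]oxan-2-one, trans-dibromide from anti addition (both anti diastereomers) | O=C1C(Br)C(Br)C[C@H]([C@H]2COC(=O)C2)O1 | intermediate
10 | (6R)-3-bromo-6-[(3R)-5-oxooxolan-3-yl]-5,6-dihydro-2H-pyran-2-one | O=C1C(Br)=CC[C@H]([C@H]2COC(=O)C2)O1 | intermediate
11 | dihydro-β-ionone, 4-(2,6,6-trimethylcyclohex-1-en-1-yl)butan-2-one | CC(=O)CCC1=C(C)CCCC1(C)C | starting material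
12 | diethyl 4-(2,6,6-trimethylcyclohex-1-en-1-yl)but-1-en-2-yl phosphate | C=C(CCC1=C(C)CCCC1(C)C)OP(=O)(OCC)OCC | intermediate
13 | 2-(but-3-yn-1-yl)-1,3,3-trimethylcyclohex-1-ene | C#CCCC1=C(C)CCCC1(C)C | intermediate
14 | dimethyl[(1E)-2-methyl-4-(2,6,6-trimethylcyclohex-1-en-1-yl)but-1-en-1-yl]alumane | C[Al](C)/C=C(\C)CCC1=C(C)CCCC1(C)C | intermediate
15 | lithium butyl(dimethyl)[(1E)-2-methyl-4-(2,6,6-trimethylcyclohex-1-en-1-yl)but-1-en-1-yl]aluminate | [Li+].CCCC[Al-](C)(C)/C=C(\C)CCC1=C(C)CCCC1(C)C | intermediate
16 | (3E)-4-methyl-6-(2,6,6-trimethylcyclohex-1-en-1-yl)hex-3-en-1-ol | OCC/C=C(\C)CCC1=C(C)CCCC1(C)C | intermediate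
17 | (3E)-1-iodo-4-methyl-6-(2,6,6-trimethylcyclohex-1-en-1-yl)hex-3-ene | ICC/C=C(\C)CCC1=C(C)CCCC1(C)C | intermediate
18 | [(3E)-4-methyl-6-(2,6,6-trimethylcyclohex-1-en-1-yl)hex-3-en-1-yl]zinc iodide | I[Zn]CC/C=C(\C)CCC1=C(C)CCCC1(C)C | intermediate
19 | (6R)-3-[(3E)-4-methyl-6-(2,6,6-trimethylcyclohex-1-en-1-yl)hex-3-en-1-yl]-6-[(3R)-5-oxooxolan-3-yl]-5,6-dihydro-2H-pyran-2-one | CC1=C(CC/C(C)=C/CCC2=CC[C@H]([C@H]3COC(=O)C3)OC2=O)C(C)(C)CCC1 | target

**Summary**

Total step count: 11. Longest linear sequence: 8 steps (steps 1 to 7, then step 11); the side chain takes 3 steps (8 to 10).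

Steps most likely to fail:

Step 4. The vinyl group carries an allylic acyloxy oxygen and may add the short-lived dichloroketene too slowly, so that oligomerisation of the ketene wins. The fallback sets out from 5 and uses a cationic two-carbon partner in place of the neutral ketene. N,N-Dimethylacetamide, Tf2O and 2,4,6-collidine in refluxing 1,2-dichloroethane give the keteniminium salt, which should add to the vinyl group to give the cyclobutaniminium triflate F1. Hydrolysis of F1 with aqueous NaHCO3 should give the chlorine-free ketone directly, so the route is rejoined at 7 and step 5 is not needed.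

Step 6. The catalyst may discriminate poorly between the two diastereotopic methylene arms (a mismatch with the C6 centre), or an uncatalysed background oxidation may erode the selectivity. The fallback sets out from 7 and gives up catalyst control. Oxidation with aqueous H2O2 in 2,2,2-trifluoroethanol should give 8 together with its epimer (6R)-6-[(3S)-5-oxooxolan-3-yl]-5,6-dihydro-2H-pyran-2-one F2. Because C6 is fixed, the two are diastereomers and can be separated by chromatography or crystallisation. The route is rejoined at 8, at the cost of the material that ends up as F2.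

Step 11. Zinc insertion may be incomplete or transmetalation slow, so that protodehalogenation, β-hydride elimination or reduction of the bromo lactone competes. The fallback sets out from 17 and changes the nucleophile to a boron ate complex (B-alkyl Suzuki–Miyaura coupling). Lithium–iodine exchange with t-BuLi (2 equiv, Et2O, −78 °C) gives the alkyllithium F3. Trapping with B-methoxy-9-borabicyclo[3.3.1]nonane gives the lithium borate F4. Coupling of F4 with 10 (PdCl2(dppf), AsPh3, aqueous K3PO4, DMF, rt) should give the target, so the route is rejoined at 19.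

Further compounds
F1 | step 4 | N,N-dimethyl-3-[(2R)-6-oxo-3,6-dihydro-2H-pyran-2-yl]cyclobutan-1-iminium trifluoromethanesulfonate | O=C1C=CC[C@H](C2CC(=[N+](C)C)C2)O1.[O-]S(=O)(=O)C(F)(F)F
F2 | step 6 | (6R)-6-[(3S)-5-oxooxolan-3-yl]-5,6-dihydro-2H-pyran-2-one | O=C1C=CC[C@H]([C@@H]2COC(=O)C2)O1
F3 | step 11 | [(3E)-4-methyl-6-(2,6,6-trimethylcyclohex-1-en-1-yl)hex-3-en-1-yl]lithium | [Li]CC/C=C(\C)CCC1=C(C)CCCC1(C)C
F4 | step 11 | lithium 9-methoxy-9-[(3E)-4-methyl-6-(2,6,6-trimethylcyclohex-1-en-1-yl)hex-3-en-1-yl]-9-boranuidabicyclo[3.3.1]nonane | [Li+].CO[B-]1(CC/C=C(\C)CCC2=C(C)CCCC2(C)C)C2CCCC1CCC2
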